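**Retrosynthetic overview**
1. 26 ⇐ 24: the last step forms the C6–O lactone bond and the C15–O bond together by palladium-catalysed 1,4-oxylactonisation of a ring diene acid (the new key step; sets C6 and the C4=C5 geometry; γ-lactone formed last).
2. 24 ⇐ 20: the ten-membered carbocycle is closed first, at C9–C10, by intramolecular Nozaki–Hiyama–Kishi coupling (sets C9); then acetate, deprotection, oxidation.
3. 20 ⇐ 7 + 13: C6–C7 by copper-catalysed SN2' coupling of a dienylzirconocene with a Baylis–Hillman bromide (sets C7 from C8, installs the diene); the C8 ester and C9 aldehyde come from the glyceraldehyde unit.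
4. 7 ⇐ 1 + 5; 13 ⇐ 10 + 11 (chiral pool, C8); 18 brings the side-chain stereocentre.

Assumption: labels C1–C15 are germacrane positions (ring C1–C10, lactone carbons C11–C13, C14 on C10, C15 on C4), and 1, 5, 8, 9, 11 and 18 are bought (11 and 18 enantiopure).

Step 1
Reactants: 1 4-{[tert-butyl(dimethyl)silyl]oxy}but-2-yn-1-ol
Product: 3 (2Z)-4-{[tert-butyl(dimethyl)silyl]oxy}-3-iodobut-2-en-1-ol, via sodium alkenylalanate 2 (not isolated)
Conditions: NaAlH2(OCH2CH2OMe)2 (1.5 equiv), THF, 0 °C; then I2, −78 → 0 °C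
Reagents that add atoms: iodine, II
Why: Alkoxide-directed trans-hydroalumination of the propargylic alcohol puts hydride on C1 and aluminium on C10 in a five-membered alanate, and iodinolysis with retention gives the Z vinyl iodide, which fixes the C1=C10 geometry (C14 trans to C2).

Step 2
Reactants: 3 (2Z)-4-{[tert-butyl(dimethyl)silyl]oxy}-3-iodobut-2-en-1-ol
Product: 4 {[(2Z)-4-bromo-2-iodobut-2-en-1-yl]oxy}(tert-butyl)dimethylsilane
Conditions: CBr4, PPh3, CH2Cl2, 0 °C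
Reagents that add atoms: carbon tetrabromide, BrC(Br)(Br)Br
Why: Appel reaction converts the primary allylic alcohol into the bromide by SN2 displacement without touching the vinyl iodide or the alkene geometry.

Step 3
Reactants: 5 2-methylbut-1-en-3-yne; 4 {[(2Z)-4-bromo-2-iodobut-2-en-1-yl]oxy}(tert-butyl)dimethylsilane
Product: 7 tert-butyl{[(2Z)-2-iodo-6-methylideneoct-2-en-7-yn-1-yl]oxy}dimethylsilane, via dimetalated enyne 6 (not isolated)
Conditions: n-BuLi (2 equiv), KOt-Bu (1 equiv), THF/hexane, −70 → −20 °C; then 4, −78 °C; then H2O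
Reagents that add atoms: none
Why: Double deprotonation (acetylenic CH, then the allylic methyl with the n-BuLi/KOt-Bu superbase) gives a dianion whose more basic allyl terminus is alkylated by the primary allylic bromide (SN2), forming C2–C3; iodine–metal exchange is uphill for this delocalised carbanion.

Step 4
Reactants: 8 prop-2-enoyl chloride; 9 2-(trimethylsilyl)ethanol
Product: 10 2-(trimethylsilyl)ethyl prop-2-enoate
Conditions: Et3N, CH2Cl2, 0 °C
Reagents that add atoms: none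
Why: O-acylation of the alcohol by the acid chloride (esterification) gives an acrylate whose ester can later be cleaved by fluoride.

Step 5
Reactants: 11 (4R)-2,2-dimethyl-1,3-dioxolane-4-carbaldehyde; 10 2-(trimethylsilyl)ethyl prop-2-enoate
Product: 12 2-(trimethylsilyl)ethyl 2-{[(4R)-2,2-dimethyl-1,3-dioxolan-4-yl](hydroxy)methyl}prop-2-enoate (both carbinol epimers)
Conditions: DABCO (0.5 equiv), neat, 20 °C, 4 d
Reagents that add atoms: none
Why: Morita–Baylis–Hillman reaction joins the acrylate α-carbon (C11) to the aldehyde carbon (C7); the new carbinol centre is a mixture that is erased in step 6, and C8 (chiral pool) is untouched.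

Step 6
Reactants: 12 2-(trimethylsilyl)ethyl 2-{[(4R)-2,2-dimethyl-1,3-dioxolan-4-yl](hydroxy)methyl}prop-2-enoate
Product: 13 2-(trimethylsilyl)ethyl (2Z)-2-(bromomethyl)-3-[(4S)-2,2-dimethyl-1,3-dioxolan-4-yl]prop-2-enoate
Conditions: NBS, Me2S, CH2Cl2, 0 → 20 °C
Reagents that add atoms: N-bromosuccinimide, O=C1CCC(=O)N1Br
Why: Corey–Kim-type bromination of the Baylis–Hillman alcohol proceeds with allylic transposition (SN2') and gives the thermodynamically favoured Z 2-(bromomethyl)enoate.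

Step 7
Reactants: 7 tert-butyl{[(2Z)-2-iodo-6-methylideneoct-2-en-7-yn-1-yl]oxy}dimethylsilane; 13 2-(trimethylsilyl)ethyl (2Z)-2-(bromomethyl)-3-[(4S)-2,2-dimethyl-1,3-dioxolan-4-yl]prop-2-enoate
Product: 15 2-(trimethylsilyl)ethyl (3R,4E,9Z)-11-{[tert-butyl(dimethyl)silyl]oxy}-3-[(4S)-2,2-dimethyl-1,3-dioxolan-4-yl]-10-iodo-2,6-dimethylideneundeca-4,9-dienoate, via dienylzirconocene chloride 14 (not isolated)
Conditions: Cp2Zr(H)Cl (1.1 equiv), THF, 20 °C; then CuBr·SMe2 (10 mol %), 13, −20 → 0 °C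
Reagents that add atoms: none
Why: Syn hydrozirconation gives the E dienylzirconocene, and copper-catalysed SN2' substitution (conjugate addition–bromide elimination) joins C6 to C7 and regenerates the 2-methylidene ester; A(1,3) strain with the cis CH2Br holds H-8 in the enoate plane and the organocopper, held by the dioxolane oxygen O-8, adds on that face anti to the C9 methylene, giving the 7,8-syn (7R) adduct.

Step 8
Reactants: 15 2-(trimethylsilyl)ethyl (3R,4E,9Z)-11-{[tert-butyl(dimethyl)silyl]oxy}-3-[(4S)-2,2-dimethyl-1,3-dioxolan-4-yl]-10-iodo-2,6-dimethylideneundeca-4,9-dienoate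
Product: 16 2-(trimethylsilyl)ethyl (3R,4E,9Z)-11-{[tert-butyl(dimethyl)silyl]oxy}-3-[(1S)-1,2-dihydroxyethyl]-10-iodo-2,6-dimethylideneundeca-4,9-dienoate
Conditions: CuCl2·2H2O (2 equiv), MeCN, 0 °C
Reagents that add atoms: none
Why: Lewis-acid-assisted hydrolysis cleaves the terminal isopropylidene acetal while the allylic silyl ether, diene and ester survive; short contact at 0 °C limits lactonisation of the freed C8 hydroxyl onto the acrylate.

Step 9
Reactants: 16 2-(trimethylsilyl)ethyl (3R,4E,9Z)-11-{[tert-butyl(dimethyl)silyl]oxy}-3-[(1S)-1,2-dihydroxyethyl]-10-iodo-2,6-dimethylideneundeca-4,9-dienoate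
Product: 17 2-(trimethylsilyl)ethyl (3R,4E,9Z)-11-{[tert-butyl(dimethyl)silyl]oxy}-3-{(1S)-1-hydroxy-2-[(triethylsilyl)oxy]ethyl}-10-iodo-2,6-dimethylideneundeca-4,9-dienoate
Conditions: Et3SiCl (1.05 equiv), imidazole, CH2Cl2, −78 °C
Reagents that add atoms: chlorotriethylsilane, CC[Si](Cl)(CC)CC
Why: Selective silylation of the primary hydroxyl (steric discrimination at low temperature) leaves the C8 hydroxyl free.

Step 10
Reactants: 17 2-(trimethylsilyl)ethyl (3R,4E,9Z)-11-{[tert-butyl(dimethyl)silyl]oxy}-3-{(1S)-1-hydroxy-2-[(triethylsilyl)oxy]ethyl}-10-iodo-2,6-dimethylideneundeca-4,9-dienoate; 18 (2R)-2-methylbutanoic acid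
Product: 19 2-(trimethylsilyl)ethyl (3R,4E,9Z)-11-{[tert-butyl(dimethyl)silyl]oxy}-10-iodo-2,6-dimethylidene-3-{(1S)-1-{[(2R)-2-methylbutanoyl]oxy}-2-[(triethylsilyl)oxy]ethyl}undeca-4,9-dienoate
Conditions: EDC·HCl, DMAP (cat.), CH2Cl2, 0 °C
Reagents that add atoms: none
Why: Steglich esterification acylates O-8 with retention at C8 and does not epimerise the α-centre of the acid at 0 °C.

Step 11
Reactants: 19 2-(trimethylsilyl)ethyl (3R,4E,9Z)-11-{[tert-butyl(dimethyl)silyl]oxy}-10-iodo-2,6-dimethylidene-3-{(1S)-1-{[(2R)-2-methylbutanoyl]oxy}-2-[(triethylsilyl)oxy]ethyl}undeca-4,9-dienoate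
Product: 20 2-(trimethylsilyl)ethyl (3R,4E,9Z)-11-{[tert-butyl(dimethyl)silyl]oxy}-10-iodo-2,6-dimethylidene-3-[(1S)-1-{[(2R)-2-methylbutanoyl]oxy}-2-oxoethyl]undeca-4,9-dienoate
Conditions: (COCl)2, DMSO, CH2Cl2, −78 → −30 °C; then Et3N, −78 → 0 °C
Reagents that add atoms: none
Why: Swern oxidation acts directly on the primary triethylsilyl ether (the chlorosulfonium salt desilylates it and the alkoxysulfonium ylide collapses to the aldehyde) while the tert-butyldimethylsilyl ether survives; low temperature protects the α-acyloxy stereocentre.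

Step 12
Reactants: 20 2-(trimethylsilyl)ethyl (3R,4E,9Z)-11-{[tert-butyl(dimethyl)silyl]oxy}-10-iodo-2,6-dimethylidene-3-[(1S)-1-{[(2R)-2-methylbutanoyl]oxy}-2-oxoethyl]undeca-4,9-dienoate
Product: 21 2-(trimethylsilyl)ethyl 2-[(1R,2E,7Z,9S,10S)-8-({[tert-butyl(dimethyl)silyl]oxy}methyl)-9-hydroxy-4-methylidene-10-{[(2R)-2-methylbutanoyl]oxy}cyclodeca-2,7-dien-1-yl]prop-2-enoate
Conditions: CrCl2 (10 equiv), NiCl2 (2 mol %), DMSO–THF (3:1), 0.002 M, 20 °C
Reagents that add atoms: none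
Why: Intramolecular Nozaki–Hiyama–Kishi reaction forms the alkenylchromium with retention of the C1=C10 geometry and closes the ten-membered ring by 1,2-addition; in the ring-closing transition state the C8 acyloxy group lies anti to the forming C9–C10 bond and the bulky chromium alkoxide points to the ring periphery, so O-8 and O-9 become trans (9S).

Step 13
Reactants: 21 2-(trimethylsilyl)ethyl 2-[(1R,2E,7Z,9S,10S)-8-({[tert-butyl(dimethyl)silyl]oxy}methyl)-9-hydroxy-4-methylidene-10-{[(2R)-2-methylbutanoyl]oxy}cyclodeca-2,7-dien-1-yl]prop-2-enoate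
Product: 22 2-(trimethylsilyl)ethyl 2-[(1R,2E,7Z,9S,10S)-9-(acetyloxy)-8-({[tert-butyl(dimethyl)silyl]oxy}methyl)-4-methylidene-10-{[(2R)-2-methylbutanoyl]oxy}cyclodeca-2,7-dien-1-yl]prop-2-enoate
Conditions: Ac2O, pyridine, DMAP (cat.), CH2Cl2, 0 °C
Reagents that add atoms: acetic anhydride, CC(=O)OC(C)=O
Why: DMAP-catalysed acetylation of the only free hydroxyl fixes the C9 acetate with retention.

Step 14
Reactants: 22 2-(trimethylsilyl)ethyl 2-[(1R,2E,7Z,9S,10S)-9-(acetyloxy)-8-({[tert-butyl(dimethyl)silyl]oxy}methyl)-4-methylidene-10-{[(2R)-2-methylbutanoyl]oxy}cyclodeca-2,7-dien-1-yl]prop-2-enoate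
Product: 23 2-[(1R,2E,7Z,9S,10S)-9-(acetyloxy)-8-(hydroxymethyl)-4-methylidene-10-{[(2R)-2-methylbutanoyl]oxy}cyclodeca-2,7-dien-1-yl]prop-2-enoic acid
Conditions: Bu4NF, AcOH (1:1, 3 equiv), THF, 0 → 20 °C
Reagents that add atoms: none
Why: Fluoride removes the tert-butyldimethylsilyl ether and triggers β-elimination of the 2-(trimethylsilyl)ethyl ester in one operation; acetic acid buffering suppresses acetyl migration from O-9 to O-14 and deconjugation at C7.

Step 15
Reactants: 23 2-[(1R,2E,7Z,9S,10S)-9-(acetyloxy)-8-(hydroxymethyl)-4-methylidene-10-{[(2R)-2-methylbutanoyl]oxy}cyclodeca-2,7-dien-1-yl]prop-2-enoic acid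
Product: 24 2-[(1R,2E,7E,9S,10S)-9-(acetyloxy)-8-formyl-4-methylidene-10-{[(2R)-2-methylbutanoyl]oxy}cyclodeca-2,7-dien-1-yl]prop-2-enoic acid
Conditions: Dess–Martin periodinane, CH2Cl2, 0 °C
Reagents that add atoms: none
Why: Dess–Martin oxidation turns the allylic alcohol into the enal without isomerising C1=C10 (aldehyde stays trans to C2) and tolerates the free acid and the diene.

Step 16
Reactants: 24 2-[(1R,2E,7E,9S,10S)-9-(acetyloxy)-8-formyl-4-methylidene-10-{[(2R)-2-methylbutanoyl]oxy}cyclodeca-2,7-dien-1-yl]prop-2-enoic acid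
Product: 26 (1(10)E,4E,6R,7S,8S,9S)-9-(acetyloxy)-15-hydroxy-8-{[(2R)-2-methylbutanoyl]oxy}-14-oxogermacra-1(10),4,11(13)-trien-12,6-olide, via C15 trifluoroacetate 25 (not isolated)
Conditions: Pd(O2CCF3)2 (10 mol %), 1,4-benzoquinone (2 equiv), CF3CO2H (5 equiv), LiO2CCF3 (2 equiv), acetone, 20 °C; then MeOH, NaHCO3 (cat.), 0 °C
Reagents that add atoms: trifluoroacetic acid, OC(=O)C(F)(F)F
Why: Proposed new method: divalent palladium binds the cross-conjugated C15=C4–C5=C6 diene, the tethered acrylic acid attacks C6 anti to the metal (5-exo oxypalladation) to give a π-allylpalladium over C5–C4–C15, and benzoquinone then triggers trifluoroacetate attack at the unsubstituted C15 terminus and reoxidises zerovalent palladium, so the C6–O lactone bond, the C15–O bond and the C4=C5 double bond form together; the E-cyclodecene torsion (C8 anticlinal to C5 about C6–C7) lets the acid reach only the face that gives the trans-fused 6R lactone, and the ring-cis C4=C5 geometry follows from the s-trans diene (C3 syn to C6), the allyl geometry a ten-membered ring tolerates; the closest known reaction type is the palladium/benzoquinone intramolecular 1,4-oxylactonisation (1,4-acyloxy-lactonisation) of simple diene acids, not yet shown for a 2-substituted diene set across a medium ring, for an acrylic acid nucleophile, or with trifluoroacetate as a second nucleophile that methanolysis removes to free the C15 alcohol.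

**Compound list**
1 | 4-{[tert-butyl(dimethyl)silyl]oxy}but-2-yn-1-ol | OCC#CCO[Si](C)(C)C(C)(C)C | starting material
2 | sodium 2,2-bis(2-methoxyethoxy)-3-({[tert-butyl(dimethyl)silyl]oxy}methyl)-2,5-dihydro-1,2-oxaaluminol-2-uide (cyclic alkenylalanate) | [Na+].COCCO[Al-]1(OCCOC)OCC=C1CO[Si](C)(C)C(C)(C)C | intermediate
3 | (2Z)-4-{[tert-butyl(dimethyl)silyl]oxy}-3-iodobut-2-en-1-ol | OC/C=C(\I)CO[Si](C)(C)C(C)(C)C | intermediate
4 | {[(2Z)-4-bromo-2-iodobut-2-en-1-yl]oxy}(tert-butyl)dimethylsilane | BrC/C=C(\I)CO[Si](C)(C)C(C)(C)C | intermediate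
5 | 2-methylbut-1-en-3-yne | C=C(C)C#C | starting material
6 | lithium potassium 2-methylidenebut-3-yne-1,4-diide (dimetalated 5) | [Li+].[K+].[CH2-]C(=C)C#[C-] | intermediate
7 | tert-butyl{[(2Z)-2-iodo-6-methylideneoct-2-en-7-yn-1-yl]oxy}dimethylsilane | C#CC(=C)CC/C=C(\I)CO[Si](C)(C)C(C)(C)C | intermediate
8 | prop-2-enoyl chloride | C=CC(=O)Cl | starting material
9 | 2-(trimethylsilyl)ethanol | OCC[Si](C)(C)C | starting material
10 | 2-(trimethylsilyl)ethyl prop-2-enoate | C=CC(=O)OCC[Si](C)(C)C | intermediate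
11 | (4R)-2,2-dimethyl-1,3-dioxolane-4-carbaldehyde | O=C[C@H]1COC(C)(C)O1 | starting material
12 | 2-(trimethylsilyl)ethyl 2-{[(4R)-2,2-dimethyl-1,3-dioxolan-4-yl](hydroxy)methyl}prop-2-enoate (both carbinol epimers) | C=C(C(=O)OCC[Si](C)(C)C)C(O)[C@H]1COC(C)(C)O1 | intermediate
13 | 2-(trimethylsilyl)ethyl (2Z)-2-(bromomethyl)-3-[(4S)-2,2-dimethyl-1,3-dioxolan-4-yl]prop-2-enoate | BrC/C(C(=O)OCC[Si](C)(C)C)=C\[C@H]1COC(C)(C)O1 | intermediate
14 | chlorobis(cyclopentadienyl)[(1E,6Z)-8-{[tert-butyl(dimethyl)silyl]oxy}-7-iodo-3-methylideneocta-1,6-dien-1-yl]zirconium | Cl[Zr](/C=C/C(=C)CC/C=C(\I)CO[Si](C)(C)C(C)(C)C)(C1C=CC=C1)C1C=CC=C1 | intermediate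
15 | 2-(trimethylsilyl)ethyl (3R,4E,9Z)-11-{[tert-butyl(dimethyl)silyl]oxy}-3-[(4S)-2,2-dimethyl-1,3-dioxolan-4-yl]-10-iodo-2,6-dimethylideneundeca-4,9-dienoate | C=C(C(=O)OCC[Si](C)(C)C)[C@@H](/C=C/C(=C)CC/C=C(\I)CO[Si](C)(C)C(C)(C)C)[C@H]1COC(C)(C)O1 | intermediate
16 | 2-(trimethylsilyl)ethyl (3R,4E,9Z)-11-{[tert-butyl(dimethyl)silyl]oxy}-3-[(1S)-1,2-dihydroxyethyl]-10-iodo-2,6-dimethylideneundeca-4,9-dienoate | C=C(C(=O)OCC[Si](C)(C)C)[C@@H](/C=C/C(=C)CC/C=C(\I)CO[Si](C)(C)C(C)(C)C)[C@H](O)CO | intermediate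
17 | 2-(trimethylsilyl)ethyl (3R,4E,9Z)-11-{[tert-butyl(dimethyl)silyl]oxy}-3-{(1S)-1-hydroxy-2-[(triethylsilyl)oxy]ethyl}-10-iodo-2,6-dimethylideneundeca-4,9-dienoate | C=C(C(=O)OCC[Si](C)(C)C)[C@@H](/C=C/C(=C)CC/C=C(\I)CO[Si](C)(C)C(C)(C)C)[C@H](O)CO[Si](CC)(CC)CC | intermediate
18 | (2R)-2-methylbutanoic acid | CC[C@@H](C)C(=O)O | starting material
19 | 2-(trimethylsilyl)ethyl (3R,4E,9Z)-11-{[tert-butyl(dimethyl)silyl]oxy}-10-iodo-2,6-dimethylidene-3-{(1S)-1-{[(2R)-2-methylbutanoyl]oxy}-2-[(triethylsilyl)oxy]ethyl}undeca-4,9-dienoate | C=C(C(=O)OCC[Si](C)(C)C)[C@@H](/C=C/C(=C)CC/C=C(\I)CO[Si](C)(C)C(C)(C)C)[C@H](OC(=O)[C@H](C)CC)CO[Si](CC)(CC)CC | intermediate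
20 | 2-(trimethylsilyl)ethyl (3R,4E,9Z)-11-{[tert-butyl(dimethyl)silyl]oxy}-10-iodo-2,6-dimethylidene-3-[(1S)-1-{[(2R)-2-methylbutanoyl]oxy}-2-oxoethyl]undeca-4,9-dienoate | C=C(C(=O)OCC[Si](C)(C)C)[C@@H](/C=C/C(=C)CC/C=C(\I)CO[Si](C)(C)C(C)(C)C)[C@H](OC(=O)[C@H](C)CC)C=O | intermediate
21 | 2-(trimethylsilyl)ethyl 2-[(1R,2E,7Z,9S,10S)-8-({[tert-butyl(dimethyl)silyl]oxy}methyl)-9-hydroxy-4-methylidene-10-{[(2R)-2-methylbutanoyl]oxy}cyclodeca-2,7-dien-1-yl]prop-2-enoate | C=C(C(=O)OCC[Si](C)(C)C)[C@H]1/C=C/C(=C)CC/C=C(/CO[Si](C)(C)C(C)(C)C)[C@H](O)[C@H]1OC(=O)[C@H](C)CC | intermediate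
22 | 2-(trimethylsilyl)ethyl 2-[(1R,2E,7Z,9S,10S)-9-(acetyloxy)-8-({[tert-butyl(dimethyl)silyl]oxy}methyl)-4-methylidene-10-{[(2R)-2-methylbutanoyl]oxy}cyclodeca-2,7-dien-1-yl]prop-2-enoate | C=C(C(=O)OCC[Si](C)(C)C)[C@H]1/C=C/C(=C)CC/C=C(/CO[Si](C)(C)C(C)(C)C)[C@H](OC(C)=O)[C@H]1OC(=O)[C@H](C)CC | intermediate
23 | 2-[(1R,2E,7Z,9S,10S)-9-(acetyloxy)-8-(hydroxymethyl)-4-methylidene-10-{[(2R)-2-methylbutanoyl]oxy}cyclodeca-2,7-dien-1-yl]prop-2-enoic acid | C=C(C(=O)O)[C@H]1/C=C/C(=C)CC/C=C(/CO)[C@H](OC(C)=O)[C@H]1OC(=O)[C@H](C)CC | intermediate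
24 | 2-[(1R,2E,7E,9S,10S)-9-(acetyloxy)-8-formyl-4-methylidene-10-{[(2R)-2-methylbutanoyl]oxy}cyclodeca-2,7-dien-1-yl]prop-2-enoic acid | C=C(C(=O)O)[C@H]1/C=C/C(=C)CC/C=C(/C=O)[C@H](OC(C)=O)[C@H]1OC(=O)[C@H](C)CC | intermediate
25 | 15-O-(trifluoroacetyl) derivative of 26 | C=C1C(=O)O[C@@H]2/C=C(/COC(=O)C(F)(F)F)CC/C=C(/C=O)[C@H](OC(C)=O)[C@@H](OC(=O)[C@H](C)CC)[C@@H]12 | intermediate
26 | (1(10)E,4E,6R,7S,8S,9S)-9-(acetyloxy)-15-hydroxy-8-{[(2R)-2-methylbutanoyl]oxy}-14-oxogermacra-1(10),4,11(13)-trien-12,6-olide (both ring double bonds ring-cis) | C=C1C(=O)O[C@@H]2/C=C(/CO)CC/C=C(/C=O)[C@H](OC(C)=O)[C@@H](OC(=O)[C@H](C)CC)[C@@H]12 | target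

**Step count**
Total steps: 16. Longest linear sequence: 13 (steps 1–3 then 7–16; the same length through steps 4–6 then 7–16).

**Three steps most likely to fail**

Step 16 (the proposed new oxylactonisation). Possible failures are β-hydride loss from the π-allyl intermediate, attack at the wrong terminus, or the wrong C6 or C4=C5 outcome. The fallback uses known chemistry, sets out from 24 and returns at 26. The 1,1-disubstituted diene terminus of 24 is epoxidised (mCPBA, NaHCO3, CH2Cl2, −20 °C) to the vinyl oxirane F1 (either C4 epimer). Pd(PPh3)4 (5 mol %) in THF then opens the vinyl epoxide with zerovalent palladium to a π-allyl/alkoxide pair, and the tethered carboxylate closes the γ-lactone at C6 (Tsuji–Trost 1,4-addition to a vinyl epoxide). This gives 26 directly as an isomer of F1, with the C15 alkoxide becoming the free alcohol.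

Step 12 (ring closure and C9). The C9 configuration rests on a conformational argument and is the weakest stereochemical claim in the route. The fallback sets out from 20 and returns at 21. If the coupling gives mainly the 9R alcohol F2, the alcohol mixture is oxidised (Dess–Martin periodinane, CH2Cl2) to the ring enone F3. C9 is then set by reagent control with (S)-2-methyl-CBS-oxazaborolidine and catecholborane at −78 °C, with the alkenyl group as the large substituent, to give 21.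

Step 7 (SN2' coupling and C7). The facial selectivity could instead follow the Felkin-type mode (addition anti to O-8), which would give the 7-epimer. The fallback sets out from 7 (through 14) and 10, and returns at 19. The same chemistry is run with the enantiomeric aldehyde, (4S)-2,2-dimethyl-1,3-dioxolane-4-carbaldehyde F4. Baylis–Hillman reaction with 10 gives adduct F5, and NBS/Me2S gives the Z allylic bromide F6. Coupling of F6 with 14 under the step 7 conditions gives, in the anti mode, the adduct F7, which has the required C7 configuration and the opposite C8. Acetal hydrolysis gives diol F8 and selective silylation gives the triethylsilyl ether F9. Mitsunobu esterification of F9 with 18 (PPh3, DIAD, toluene, 0 °C) then forms the C8–O ester bond with inversion and gives 19.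

**Further compounds**
F1 | step 16 | 4,15-epoxide of 24: 2-[(1R,2E,7E,9S,10S)-9-(acetyloxy)-8-formyl-10-{[(2R)-2-methylbutanoyl]oxy}-4-spiro-oxiranylcyclodeca-2,7-dien-1-yl]prop-2-enoic acid (both C4 epimers) | C=C(C(=O)O)[C@H]1/C=C/C2(CO2)CC/C=C(/C=O)[C@H](OC(C)=O)[C@H]1OC(=O)[C@H](C)CC
F2 | step 12 | 2-(trimethylsilyl)ethyl 2-[(1R,2E,7Z,9R,10S)-8-({[tert-butyl(dimethyl)silyl]oxy}methyl)-9-hydroxy-4-methylidene-10-{[(2R)-2-methylbutanoyl]oxy}cyclodeca-2,7-dien-1-yl]prop-2-enoate (9-epimer of 21) | C=C(C(=O)OCC[Si](C)(C)C)[C@H]1/C=C/C(=C)CC/C=C(/CO[Si](C)(C)C(C)(C)C)[C@@H](O)[C@H]1OC(=O)[C@H](C)CC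
F3 | step 12 | 2-(trimethylsilyl)ethyl 2-[(1R,2E,7Z,10S)-8-({[tert-butyl(dimethyl)silyl]oxy}methyl)-4-methylidene-10-{[(2R)-2-methylbutanoyl]oxy}-9-oxocyclodeca-2,7-dien-1-yl]prop-2-enoate | C=C(C(=O)OCC[Si](C)(C)C)[C@H]1/C=C/C(=C)CC/C=C(/CO[Si](C)(C)C(C)(C)C)C(=O)[C@H]1OC(=O)[C@H](C)CC
F4 | step 7 | (4S)-2,2-dimethyl-1,3-dioxolane-4-carbaldehyde | O=C[C@@H]1COC(C)(C)O1
F5 | step 7 | 2-(trimethylsilyl)ethyl 2-{[(4S)-2,2-dimethyl-1,3-dioxolan-4-yl](hydroxy)methyl}prop-2-enoate (both carbinol epimers) | C=C(C(=O)OCC[Si](C)(C)C)C(O)[C@@H]1COC(C)(C)O1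
F6 | step 7 | 2-(trimethylsilyl)ethyl (2Z)-2-(bromomethyl)-3-[(4R)-2,2-dimethyl-1,3-dioxolan-4-yl]prop-2-enoate | BrC/C(C(=O)OCC[Si](C)(C)C)=C\[C@@H]1COC(C)(C)O1
F7 | step 7 | 2-(trimethylsilyl)ethyl (3R,4E,9Z)-11-{[tert-butyl(dimethyl)silyl]oxy}-3-[(4R)-2,2-dimethyl-1,3-dioxolan-4-yl]-10-iodo-2,6-dimethylideneundeca-4,9-dienoate | C=C(C(=O)OCC[Si](C)(C)C)[C@@H](/C=C/C(=C)CC/C=C(\I)CO[Si](C)(C)C(C)(C)C)[C@@H]1COC(C)(C)O1
F8 | step 7 | 2-(trimethylsilyl)ethyl (3R,4E,9Z)-11-{[tert-butyl(dimethyl)silyl]oxy}-3-[(1R)-1,2-dihydroxyethyl]-10-iodo-2,6-dimethylideneundeca-4,9-dienoate | C=C(C(=O)OCC[Si](C)(C)C)[C@@H](/C=C/C(=C)CC/C=C(\I)CO[Si](C)(C)C(C)(C)C)[C@@H](O)CO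
F9 | step 7 | 2-(trimethylsilyl)ethyl (3R,4E,9Z)-11-{[tert-butyl(dimethyl)silyl]oxy}-3-{(1R)-1-hydroxy-2-[(triethylsilyl)oxy]ethyl}-10-iodo-2,6-dimethylideneundeca-4,9-dienoate | C=C(C(=O)OCC[Si](C)(C)C)[C@@H](/C=C/C(=C)CC/C=C(\I)CO[Si](C)(C)C(C)(C)C)[C@@H](O)CO[Si](CC)(CC)CC
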